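The data are simulated for an exercise; noise was put on by code.

The violet flask cannot turn more than 8.80% of its starting material into target, because the overall equation takes one coupling partner per target and the charge holds 66.0 mM of it against 750 mM of starting material.

| flask | starting material | coupling partner | target | time |
|---|---|---|---|---|
| blue | 250 mM | 200 mM |  |  |
| amber | 250 mM | 200 mM | 120 mM |  |
| red | 750 mM | 200 mM |  |  |
| green | 250 mM | 100 mM |  |  |
| violet | 750 mM | 66.0 mM |  | 120 s |

| blue run: time / s | blue run: [target] / mM | amber run: time / s | amber run: [target] / mM | red run: time / s | red run: [target] / mM | green run: time / s | green run: [target] / mM |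
|---|---|---|---|---|---|---|---|
| 6.8 | 8.2 | 6.8 | 135.7 | 6.8 | 18.2 | 6.8 | 5.1 |
| 21 | 27.4 | 21 | 165.2 | 21 | 53.5 | 21 | 15.5 |
| 40 | 50.2 | 40 | 197.1 | 40 | 89.6 | 40 | 27.7 |
| 63 | 75.0 | 63 | 226.0 | 63 | 124.4 | 63 | 36.7 |
| 90 | 95.1 | 90 | 247.4 | 90 | 146.7 | 90 | 50.5 |
| 120 | 113.1 | 120 | 262.2 | 120 | 160.7 | 120 | 59.3 |

(each reading ± 1 mM)

- Overall: starting material + coupling partner -> target.
- Constant volume, constant temperature.
- A reading of a species includes what of it is bound.
- An order is taken over about fifteen percent of the charge, up and down.

- the exponent of [coupling partner] in the starting rate at the charge of the blue run (at the point where two percent of the starting material have become target)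
- the exponent of [starting material] in the starting rate at the charge of the blue run (at the point where two percent of the starting material have become target) (one fixed amount of target, the same in the runs compared)
- target in the violet run at 120 s, as a share of the starting material charged

How close to that ceiling does violet come in 120 s? Coupling partner is the limiting reagent, so I follow the share of it left, not the share made. Is that share a usable thing? The green run has half the coupling partner of the blue run. At 21 s the green run reads 15.5 mM of target and the blue run reads 27.4 mM, a ratio of 0.566, so the amount made goes roughly with c(coupling partner). At fixed c(starting material), a rate strictly proportional to c(coupling partner) takes equal shares off in equal times, whatever the charge. In violet, c(starting material) stays above 684 mM, so I treat it as pseudo-first-order.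

Which run lends the constant? At 21 s the red run, charged with 750 mM of starting material, reads 53.5 mM of target, and the blue run, charged with 250 mM, reads 27.4 mM. That ratio of 1.95 is smaller than the ratio of the charges, 3.00, so I don't scale from blue but borrow from the red run, which has violet's c(starting material). At 120 s the red run has a share 0.197 of its coupling partner not found as target. The apparent decay constant, the logarithm of the inverse of that share divided by the time, is 0.0136 s⁻¹. Carried to violet, the same share gives 53.0 mM of target, or 7.07%.

Does target disturb the loan? Between 6.8 s and 21 s the amber run, charged with 120 mM of target, gains 29.5 mM, more than the 19.2 mM of the blue run. The red run holds 160.7 mM of target at 120 s where violet can hold at most 66.0 mM, so I expect my figure to lean high.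

The forecast gives 0.75, 0.78 and 7%, on the ground that “red shows first-order decay of coupling partner with a constant of about 0.0145 /s”. Its constant is not mine, but the two percentages lie close.

The flask gives 0.83, 0.74 and 6.50%.

    starting material + coupling partner → target (0.05940 M⁻¹ s⁻¹)
    starting material + coupling partner → side product (0.01500 M⁻¹ s⁻¹)
    starting material + coupling partner + target → 2 target (0.3810 M⁻² s⁻¹)
    starting material + coupling partner ⇌ idle substrate-reagent adduct, settled at all times (3.040 M⁻¹)

The path from starting material, coupling partner and target to two target moves the readings by 22 in units of the scatter, root mean square. Violet's result corresponds to an apparent decay constant of 0.0112 s⁻¹, lower than red's 0.0136 s⁻¹. In the amber run, the blue charge plus 120 mM of target, the same constant at 120 s reads 0.0103 s⁻¹, higher than the 0.00695 s⁻¹ of the blue run.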